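Beta levels off at 20.5% left-handed product, zeta at 27.9% and delta at 31.6%, and these plateaus are my way into the new flask.

| flask | left-handed substrate | right-handed substrate | reagent | remark | time |
|---|---|---|---|---|---|
| delta | 0.17 M | 0.17 M | 0.55 M | run made earlier |  |
| zeta | 0.38 M | 0.38 M | 0.55 M | run made earlier |  |
| beta | 0.25 M | 0.25 M | 0.28 M | run made earlier |  |
| flask | 0.25 M | 0.25 M | 0.550 M |  | 10 h |

| run | time / h | left-handed product / % | left-handed substrate / % |
|---|---|---|---|
| delta | 0.0833 | 35.2 | 9.0 |
| delta | 0.200 | 34.9 | 1.2 |
| delta | 0.500 | 31.5 | 0 |
| delta | 1.33 | 31.7 | 0.2 |
| delta | 3.00 | 30.9 | 0.7 |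
| delta | 8.00 | 32.3 | 0 |
| zeta | 0.0833 | 28.7 | 11.2 |
| zeta | 0.200 | 28.8 | 3.7 |
| zeta | 0.500 | 28.1 | 0 |
| zeta | 1.33 | 28.0 | 0.8 |
| zeta | 3.00 | 28.7 | 0.1 |
| zeta | 8.00 | 26.7 | 0.6 |
| beta | 0.0833 | 20.1 | 15.5 |
| beta | 0.250 | 20.3 | 4.0 |
| beta | 0.833 | 20.6 | 0.1 |
| beta | 2.50 | 20.3 | 0 |
| beta | 8.00 | 20.6 | 0 |

(each reading ± 0.5 percentage points)

- reagent is single-handed; left-handed substrate and right-handed substrate are mirror images of each other, charged as a racemate, each of them at the stated concentration
- steps under discussion: left-handed product <-> right-handed product; left-handed substrate <-> achiral form; reagent + right-handed substrate -> right-handed product; right-handed substrate <-> achiral form; reagent + left-handed substrate -> left-handed product; achiral form -> waste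
- the handed part of reagent does not stay in what it makes, so the products of the two hands are mirror images too

* the moment within 10 h at which there is most left-handed product
* the amount of left-handed product, in percent of the left-handed substrate and right-handed substrate together charged, at that time

I start at the late end. The products are mirror images, so I take the plateaus of the two hands as equal, and the captured fraction of the charge as the sum of the two. I count the rest as lost to waste. My first estimate sets captured over lost equal to reagent level over one constant, the even-odds level, at which capture and loss run equally.

The objection is that reagent does not stay at its charge: beta uses 73.2% of its own. So I take the mean of the start and end levels. That gives an even-odds level of 0.255 M from beta, 0.268 M from zeta and 0.258 M from delta. I keep their mean, 0.261 M. Solved for the flask, the rule captures 60.5%, a plateau of 30.2% per hand.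

But the question is about the peak, the early end, where kinetic control gives way to thermodynamic control. Delta reads 35.2% at 0.0833 h and 34.9% at 0.200 h, level within the scatter, so I put its peak at their geometric middle, 0.129 h. The flask holds more substrate than delta, but zeta holds more still and stays level between the same readings, so I keep that time. The early readings stand 3.5 percentage points above the plateau in delta and 0.87 points in zeta. Interpolating by substrate charge and joining that to the plateau gives 32.7%.

The forecast says “The maximum should come as substrate runs out”, at 0.3 h with 32.3%. The flask peaks at 0.126 h with 33.4%.

    left-handed product ⇌ right-handed product (k = 0.00206 /s)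
    left-handed substrate ⇌ achiral form (K = 0.604, k = 0.0235 /s)
    reagent + right-handed substrate → right-handed product (k = 9.86 × 10⁻⁴ /M/s)
    right-handed substrate ⇌ achiral form (K = 0.604, k = 0.0235 /s)
    reagent + left-handed substrate → left-handed product (k = 0.0176 /M/s)
    achiral form → waste (k = 0.00713 /s)

The flask ends with 30.7% left-handed product against my plateau of 30.2%. Now take a neighbouring flask, the same as this one but with 0.22 M reagent. The even-odds level gives it a captured fraction of 34.1%, so 17.1% per hand, 65.9% waste and 22.5% of its reagent left. The simulated neighbouring flask ends with 22% of its reagent left, 17.1% left-handed product, 17.1% right-handed product and 65.8% waste.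

(All runs are calculated for substances that don't exist, and the scatter is random.)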